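Numbering: decalin C1–C10 as in drimanes (C11 = CH2 link, C12 = exocyclic CH2); six-ring C1'–C6' with C7' = its CH2O carbon; acid C1''–C4''.
Cuts, in order: the C7'O–C1'' ester; the C1'–C2' epoxide and both ring carbonyls (back to a C6' phenol / C3' methyl ether arene); C8=C12; C3–C4 (ring A); a C4–C7 bond is then added; last, C9–C11 and C1–C10 are cut together.
Enabling feature: ring B (C5–C10) with sp2 C8, the methyl-bearing quaternary C10, C5 and the gem-dimethyl carbon C4 becomes the verbenone skeleton once C4 is tied to C7. Its C8=O/C9=C10 enone accepts C1 at C10 and C11 at C9 in one flask.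
Forward: ring B is bought inside the bicycle; three-component coupling; the C4–C7 cyclobutane bond is cut; ring A closes by attack of a C4 radical on a C3 aldehyde; C8 is methylenated; the arene becomes the epoxyquinone; the acid is attached last.
Stereochemistry: C5 from (+)-verbenone, C10 from its gem-dimethyl bridge, C9 by equilibration beside the C8 ketone, C3 (axial 3α-OH) by a bulky hydride, C1'/C2' by tartrate-mediated epoxidation, C2''/C3'' from D-threonine.

Key step: step 7

Remark: Ar = 5-methoxy-4-(methoxycarbonyl)-2-(triisopropylsilyloxy)phenyl, bound to C11 through C1'. C9 (compounds 11–15) and C3 (compounds 15–17) are carried as epimer mixtures and written without a descriptor until steps 12 and 15 fix them.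
Remark: diisopropyl D-(−)-tartrate is assumed to be the enantiomer whose sodium complex directs the peroxide to the face giving the (1'S,2'R)-epoxide. If the sense is the reverse, the L-(+)-ester takes its place in the same step.

Step 1
Reactants: 1 4-bromo-2,5-dimethoxybenzaldehyde
Product: 2 4-bromo-2-hydroxy-5-methoxybenzaldehyde
Conditions: BCl3 (1.2 equiv), CH2Cl2, −78 °C → rt; H2O
Reagents that add atoms: none
Why: Chelation-directed aryl ether cleavage, in which boron binds the formyl oxygen and the ortho methoxy group in a six-membered chelate, so that only the future C6' oxygen is freed and the two ring oxygens become different.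

Step 2
Reactants: 2 4-bromo-2-hydroxy-5-methoxybenzaldehyde
Product: 3 methyl 4-formyl-5-hydroxy-2-methoxybenzoate
Conditions: Pd(OAc)2 (5 mol%), dppf (10 mol%), CO (1 atm), Et3N, MeOH/DMF, 70 °C
Reagents that add atoms: carbon monoxide [C-]#[O+]; methanol CO
Why: Palladium-catalysed alkoxycarbonylation of an aryl bromide activated by the para formyl group brings in C7' at the ester level, which deactivates the ring and cannot ionise under the Lewis acid of step 8 as a benzylic ester or ether could.

Step 3
Reactants: 3 methyl 4-formyl-5-hydroxy-2-methoxybenzoate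
Product: 4 methyl 4-formyl-2-methoxy-5-(triisopropylsilyloxy)benzoate
Conditions: TIPSOTf, 2,6-lutidine, CH2Cl2, 0 °C
Reagents that add atoms: triisopropylsilyl triflate CC(C)[Si](OS(=O)(=O)C(F)(F)F)(C(C)C)C(C)C
Why: O-silylation of the hydrogen-bonded phenol with the reactive silyl triflate gives a bulky aryl silyl ether that tolerates enolates, acid and hydrides and leaves later with fluoride.

Step 4
Reactants: 4 methyl 4-formyl-2-methoxy-5-(triisopropylsilyloxy)benzoate
Product: 5 methyl 4-(hydroxymethyl)-2-methoxy-5-(triisopropylsilyloxy)benzoate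
Conditions: NaBH4, THF/MeOH, −10 °C; aq NH4Cl
Reagents that add atoms: none
Why: Chemoselective borohydride reduction of the aldehyde beside the benzoate, kept cold and short so that the bulky silyl group does not migrate to the new alkoxide.

Step 5
Reactants: 5 methyl 4-(hydroxymethyl)-2-methoxy-5-(triisopropylsilyloxy)benzoate
Product: 6 methyl 4-(bromomethyl)-2-methoxy-5-(triisopropylsilyloxy)benzoate
Conditions: CBr4, PPh3, CH2Cl2, 0 °C
Reagents that add atoms: carbon tetrabromide BrC(Br)(Br)Br
Why: The Appel reaction turns the primary benzylic alcohol into the bromide under neutral conditions that leave the silyl ether and ester alone.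

Step 6
Reactants: 7 (3-bromopropoxy)(tert-butyl)dimethylsilane
Product: 8 3-(tert-butyldimethylsilyloxy)propylmagnesium bromide
Conditions: Mg turnings, trace I2, THF, 25–40 °C
Reagents that add atoms: magnesium [Mg]
Why: Grignard formation by direct magnesium insertion into a primary bromide; the oxygen sits γ to magnesium, so no β-elimination is possible, and C3 is carried as a silyl ether because an acetal would not outlast the Lewis acid of step 8.

Step 7
Reactants: 9 (1R,5R)-(+)-verbenone; 8 3-(tert-butyldimethylsilyloxy)propylmagnesium bromide; 6 methyl 4-(bromomethyl)-2-methoxy-5-(triisopropylsilyloxy)benzoate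
Product: 11 9-(ArCH2)-10-(3-silyloxypropyl) pinanone (chain anti to the gem-dimethyl bridge; C9 epimers), via bromomagnesium enolate 10 (not isolated)
Conditions: 8 (1.2 equiv), CuBr·SMe2 (10 mol%), THF, −40 → 0 °C; then 6 (1.4 equiv), DMPU, −20 °C → rt
Reagents that add atoms: none
Why: The alkylcopper species formed from 8 and catalytic CuBr·SMe2 complexes the enone of 9, transfers the C1 carbon to the β-carbon C10 (C1–C10) and leaves the bromomagnesium enolate 10, which, once DMPU has loosened its aggregates, displaces bromide from 6 in an SN2 reaction at C9 (C9–C11). The closest known reaction type is the tandem conjugate addition–enolate alkylation (three-component coupling) of cyclic enones, and copper-mediated Grignard addition to verbenone itself is established chemistry. No ring is closed in this step. C10 is controlled by the gem-dimethyl bridge (C4), whose inner methyl group covers one enone face, so that the chain enters from the methylene-bridge (C6) face and ends trans to the C5–C4 bond with the methyl group cis to it, the relationship of a trans-decalin; C9 is not controlled reliably (entry of 6 anti to the bridge, giving the 9α-benzyl epimer, should prevail) and is put right in step 12. The step needs 1,4- rather than 1,2-addition, which copper provides, and a single, non-scrambling enolate, which the substrate provides because the other α-carbon C7 is a bridgehead that cannot enolise. Double alkylation is shut off because the remaining C9–H sits between the carbonyl group and a quaternary carbon, and the ester para to the CH2Br group keeps 6 from ionising, so that it reacts only as an SN2 partner.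

Step 8
Reactants: 11 9-(ArCH2)-10-(3-silyloxypropyl) pinanone
Product: 12 C7=C8 enol acetate of the ring B ketone with 5-isopropenyl (5α-H), 10β-methyl and 10-(3-acetoxypropyl) groups (C9 epimers)
Conditions: BF3·OEt2, Zn(OAc)2, Ac2O, 0 °C → rt
Reagents that add atoms: acetic anhydride CC(=O)OC(C)=O
Why: Lewis-acid-induced heterolysis of the strained C7–C4 bond next to the complexed ketone gives a tertiary C4 cation and a C7=C8 enolate, quenched by loss of a methyl proton (isopropenyl) and by O-acetylation as known for 4,4-disubstituted nopinones; the same medium acetolyses the primary silyl ether, while C5, C10, the benzoate and the less basic, bulkier aryl silyl ether are not touched.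

Step 9
Reactants: 12 enol acetate / primary acetate
Product: 13 keto alcohol: 9-(ArCH2)-10-(3-hydroxypropyl)-5-isopropenyl-10-methyl ring B 8-ketone (C9 epimers)
Conditions: catalytic K2CO3, MeOH, 0 °C
Reagents that add atoms: none
Why: Base-catalysed transesterification (Zemplén-type methanolysis) removes the enol acetate, which tautomerises to the C8 ketone, and the primary acetate, whereas exchange at the methyl benzoate is degenerate in methanol and the hindered aryl silyl ether should survive the short, cold exposure.

Step 10
Reactants: 13 keto alcohol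
Product: 14 keto aldehyde (C3 = CHO; C9 epimers)
Conditions: Dess–Martin periodinane, CH2Cl2, 0 °C → rt
Reagents that add atoms: none
Why: Dess–Martin oxidation stops at the aldehyde, works without base, so that no aldol reaction between the C3 aldehyde and the C8 ketone is triggered, and leaves the isopropenyl group alone.

Step 11
Reactants: 14 keto aldehyde
Product: 15 11-Ar-3-hydroxy-12-nordriman-8-one (trans-decalin, 5α-H, 10β-CH3; C3 and C9 epimers)
Conditions: Fe(acac)3 (30 mol%), PhSiH3, degassed EtOH, 60 °C
Reagents that add atoms: none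
Why: Metal-hydride hydrogen-atom-transfer reductive alkene–carbonyl cyclisation, in which the iron hydride gives H to the CH2 terminus of the isopropenyl group, the tertiary C4 radical adds 6-exo to the aldehyde carbon C3 and the alkoxy radical is reduced and protonated; the ring fusion can only be trans because C4 and C1 are trans-diequatorial on ring B, and the C3 epimers are levelled in steps 14 and 15.

Step 12
Reactants: 15 11-Ar-3-hydroxy-12-nordriman-8-one (C9 epimers)
Product: 16 (9R)-11-Ar-3-hydroxy-12-nordriman-8-one (equatorial 9β-CH2Ar, 9α-H; C3 epimers)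
Conditions: catalytic p-TsOH·H2O, MeOH, 60 °C; minor epimer resubmitted
Reagents that add atoms: none
Why: Acid-catalysed keto–enol equilibration through the more substituted C8=C9 enol, safe now that no alkene is left, should drain the mixture toward the equatorial 9β-CH2Ar isomer, which is the more stable one in the rigid trans-decalin and also the one formed by axial protonation on the α-face away from the axial C10 methyl group; the alkoxide-sensitive aryl silyl ether tolerates acid.

Step 13
Reactants: 16 (9R)-11-Ar-3-hydroxy-12-nordriman-8-one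
Product: 17 11-Ar-drim-8(12)-en-3-ol (C3 epimers)
Conditions: Zn, CH2Br2, TiCl4, THF/CH2Cl2, 0 °C → rt
Reagents that add atoms: dibromomethane BrCBr
Why: Takai–Lombardo methylenation, whose non-basic gem-dimetallic reagent converts hindered, enolisable ketones without epimerising the α-centre C9 and spares esters, free hydroxyl groups and silyl ethers, which a phosphorus ylide at the temperature needed here would not.

Step 14
Reactants: 17 11-Ar-drim-8(12)-en-3-ol
Product: 18 11-Ar-drim-8(12)-en-3-one
Conditions: Dess–Martin periodinane, CH2Cl2, rt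
Reagents that add atoms: none
Why: Dess–Martin oxidation merges both C3 epimers into one ketone without touching the exocyclic alkene or the protected arene.

Step 15
Reactants: 18 11-Ar-drim-8(12)-en-3-one
Product: 20 (3R)-3α-hydroxydrim-8(12)-ene with 4-(hydroxymethyl)-5-methoxy-2-(triisopropylsilyloxy)phenyl at C11, via 3α-hydroxy benzoate 19 (not isolated)
Conditions: LiBH(s-Bu)3 (L-Selectride), THF, −78 °C; then i-Bu2AlH (DIBAL-H), −78 → 0 °C; aq work-up
Reagents that add atoms: none
Why: Diastereoselective ketone reduction by a bulky trialkylborohydride, which approaches the 4,4-dimethyl-3-ketone along the equatorial trajectory and so gives the axial 3α-alcohol (3R) as in 3-oxo triterpenoids, followed in the same flask by aluminium hydride reduction of the benzoate to the C7' alcohol.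

Step 16
Reactants: 20 silyl-protected diol
Product: 21 free C6' phenol (4-methoxyphenol type) with C7' and 3α hydroxyl groups
Conditions: Bu4NF, AcOH, THF, 0 °C
Reagents that add atoms: none
Why: Fluoride-induced desilylation of the aryl silyl ether, buffered with acetic acid so that the electron-rich phenoxide is protonated at once.

Step 17
Reactants: 21 phenol
Product: 22 2-[(3α-hydroxydrim-8(12)-en-11-yl)]-5-(hydroxymethyl)-4,4-dimethoxycyclohexa-2,5-dien-1-one (C6' = O, C3' = dimethyl ketal)
Conditions: PhI(OAc)2, MeOH, 0 °C
Reagents that add atoms: methanol CO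
Why: Hypervalent-iodine oxidative dearomatisation of a 4-methoxyphenol in methanol gives the p-quinone monoketal with the carbonyl group at C6', which makes the two ring alkenes different (C1'=C2' α-alkyl with a free β-CH, C4'=C5' β-substituted).

Step 18
Reactants: 22 quinone monoketal
Product: 23 (1'S,2'R)-1',2'-epoxide of 22
Conditions: Ph3COOH, NaN(SiMe3)2, diisopropyl D-(−)-tartrate, toluene, −50 °C
Reagents that add atoms: trityl hydroperoxide OOC(c1ccccc1)(c1ccccc1)c1ccccc1
Why: Weitz–Scheffer nucleophilic epoxidation in its tartrate-mediated form, in which the peroxide anion adds to the unsubstituted β-carbon C2' rather than to the fully substituted C4', and the chiral sodium tartrate aggregate anchored on the free C7' hydroxyl group selects the face and sets C1' and C2' together.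

Step 19
Reactants: 24 D-threonine
Product: 25 (2R,3S)-2,3-dihydroxybutanoic acid
Conditions: NaNO2, 1 M aq H2SO4, 0 °C → rt
Reagents that add atoms: water O
Why: Diazotisation of an α-amino acid replaces nitrogen by hydroxyl with net retention at C2'' through double inversion via the α-lactone, and C3'' is not involved.

Step 20
Reactants: 25 (2R,3S)-2,3-dihydroxybutanoic acid
Product: 27 (2R,3S)-2,3-bis(triethylsilyloxy)butanoic acid, via triethylsilyl ester 26 (not isolated)
Conditions: Et3SiCl (3.3 equiv), imidazole, DMF, 0 °C → rt; then H2O/THF, 0 °C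
Reagents that add atoms: chlorotriethylsilane CC[Si](Cl)(CC)CC
Why: Persilylation followed by selective hydrolysis of the far more labile silyl ester frees the acid while both silyl ethers stay.

Step 21
Reactants: 23 (1'S,2'R)-epoxy ketal alcohol; 27 (2R,3S)-2,3-bis(triethylsilyloxy)butanoic acid
Product: 28 C7' ester of 23 with 27
Conditions: EDC·HCl, catalytic DMAP, CH2Cl2, 0 °C → rt
Reagents that add atoms: none
Why: Steglich-type carbodiimide esterification acylates the primary allylic C7' hydroxyl group and not the axial, neopentyl C3 hydroxyl group, under conditions mild enough for the epoxide, the ketal and the α-centre of the acid.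

Step 22
Reactants: 28 protected ester
Product: 29 neomacrophorin I
Conditions: 48% aq HF, MeCN, 0 °C → rt
Reagents that add atoms: water O
Why: Acidic global deprotection, in which aqueous HF cleaves both triethylsilyl ethers and hydrolyses the dimethyl ketal to the C3' ketone, conditions that electron-poor epoxy enones and exocyclic alkenes tolerate.

Compound list
1 | 4-bromo-2,5-dimethoxybenzaldehyde | O=Cc1cc(OC)c(Br)cc1OC | starting material
2 | 4-bromo-2-hydroxy-5-methoxybenzaldehyde | O=Cc1cc(OC)c(Br)cc1O | intermediate
3 | methyl 4-formyl-5-hydroxy-2-methoxybenzoate | COC(=O)c1cc(O)c(C=O)cc1OC | intermediate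
4 | methyl 4-formyl-2-methoxy-5-(triisopropylsilyloxy)benzoate | COC(=O)c1cc(O[Si](C(C)C)(C(C)C)C(C)C)c(C=O)cc1OC | intermediate
5 | methyl 4-(hydroxymethyl)-2-methoxy-5-(triisopropylsilyloxy)benzoate | COC(=O)c1cc(O[Si](C(C)C)(C(C)C)C(C)C)c(CO)cc1OC | intermediate
6 | methyl 4-(bromomethyl)-2-methoxy-5-(triisopropylsilyloxy)benzoate | COC(=O)c1cc(O[Si](C(C)C)(C(C)C)C(C)C)c(CBr)cc1OC | intermediate
7 | (3-bromopropoxy)(tert-butyl)dimethylsilane | BrCCCO[Si](C)(C)C(C)(C)C | starting material
8 | 3-(tert-butyldimethylsilyloxy)propylmagnesium bromide | Br[Mg]CCCO[Si](C)(C)C(C)(C)C | intermediate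
9 | (1R,5R)-(+)-verbenone | O=C1C=C(C)[C@H]2C[C@@H]1C2(C)C | starting material
10 | bromomagnesium C8=C9 enolate of the 10-alkylated pinanone | Br[Mg]OC1=C[C@@](C)(CCCO[Si](C)(C)C(C)(C)C)[C@H]2C[C@@H]1C2(C)C | intermediate (not isolated)
11 | 3-(ArCH2)-4-[3-(tert-butyldimethylsilyloxy)propyl]-4,6,6-trimethylbicyclo[3.1.1]heptan-2-one, chain anti to the gem-dimethyl bridge, C9 epimers | O=C1C(Cc3cc(OC)c(C(=O)OC)cc3O[Si](C(C)C)(C(C)C)C(C)C)[C@@](C)(CCCO[Si](C)(C)C(C)(C)C)[C@H]2C[C@@H]1C2(C)C | intermediate
12 | ring B C7=C8 enol acetate with 5-isopropenyl, 10β-methyl, 10-(3-acetoxypropyl), 9-CH2Ar | CC(=O)OC1=CC[C@@H](C(C)=C)[C@](C)(CCCOC(C)=O)C1Cc2cc(OC)c(C(=O)OC)cc2O[Si](C(C)C)(C(C)C)C(C)C | intermediate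
13 | ring B 8-ketone with 10-(3-hydroxypropyl) chain | O=C1CC[C@@H](C(C)=C)[C@](C)(CCCO)C1Cc2cc(OC)c(C(=O)OC)cc2O[Si](C(C)C)(C(C)C)C(C)C | intermediate
14 | ring B 8-ketone with 10-(3-oxopropyl) chain | O=C1CC[C@@H](C(C)=C)[C@](C)(CCC=O)C1Cc2cc(OC)c(C(=O)OC)cc2O[Si](C(C)C)(C(C)C)C(C)C | intermediate
15 | 11-Ar-3-hydroxy-12-nordriman-8-one, C3 and C9 epimers | O=C1CC[C@H]2C(C)(C)C(O)CC[C@]2(C)C1Cc3cc(OC)c(C(=O)OC)cc3O[Si](C(C)C)(C(C)C)C(C)C | intermediate
16 | (9R)-11-Ar-3-hydroxy-12-nordriman-8-one, C3 epimers | O=C1CC[C@H]2C(C)(C)C(O)CC[C@]2(C)[C@H]1Cc3cc(OC)c(C(=O)OC)cc3O[Si](C(C)C)(C(C)C)C(C)C | intermediate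
17 | 11-Ar-drim-8(12)-en-3-ol, C3 epimers | C=C1CC[C@H]2C(C)(C)C(O)CC[C@]2(C)[C@H]1Cc3cc(OC)c(C(=O)OC)cc3O[Si](C(C)C)(C(C)C)C(C)C | intermediate
18 | 11-Ar-drim-8(12)-en-3-one | C=C1CC[C@H]2C(C)(C)C(=O)CC[C@]2(C)[C@H]1Cc3cc(OC)c(C(=O)OC)cc3O[Si](C(C)C)(C(C)C)C(C)C | intermediate
19 | 11-Ar-drim-8(12)-en-3α-ol | C=C1CC[C@H]2C(C)(C)[C@H](O)CC[C@]2(C)[C@H]1Cc3cc(OC)c(C(=O)OC)cc3O[Si](C(C)C)(C(C)C)C(C)C | intermediate (not isolated)
20 | 11-[4-(hydroxymethyl)-5-methoxy-2-(triisopropylsilyloxy)phenyl]drim-8(12)-en-3α-ol | C=C1CC[C@H]2C(C)(C)[C@H](O)CC[C@]2(C)[C@H]1Cc3cc(OC)c(CO)cc3O[Si](C(C)C)(C(C)C)C(C)C | intermediate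
21 | 11-[2-hydroxy-4-(hydroxymethyl)-5-methoxyphenyl]drim-8(12)-en-3α-ol | C=C1CC[C@H]2C(C)(C)[C@H](O)CC[C@]2(C)[C@H]1Cc3cc(OC)c(CO)cc3O | intermediate
22 | 2-[(3α-hydroxydrim-8(12)-en-11-yl)]-5-(hydroxymethyl)-4,4-dimethoxycyclohexa-2,5-dien-1-one | C=C1CC[C@H]2C(C)(C)[C@H](O)CC[C@]2(C)[C@H]1CC3=CC(OC)(OC)C(CO)=CC3=O | intermediate
23 | (1'S,2'R)-1',2'-epoxide of 22 | C=C1CC[C@H]2C(C)(C)[C@H](O)CC[C@]2(C)[C@H]1C[C@]34O[C@H]3C(OC)(OC)C(CO)=CC4=O | intermediate
24 | D-threonine | OC(=O)[C@H](N)[C@H](C)O | starting material
25 | (2R,3S)-2,3-dihydroxybutanoic acid | OC(=O)[C@H](O)[C@H](C)O | intermediate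
26 | triethylsilyl (2R,3S)-2,3-bis(triethylsilyloxy)butanoate | CC[Si](CC)(CC)OC(=O)[C@H](O[Si](CC)(CC)CC)[C@H](C)O[Si](CC)(CC)CC | intermediate (not isolated)
27 | (2R,3S)-2,3-bis(triethylsilyloxy)butanoic acid | OC(=O)[C@H](O[Si](CC)(CC)CC)[C@H](C)O[Si](CC)(CC)CC | intermediate
28 | C7' (2R,3S)-2,3-bis(triethylsilyloxy)butanoate of 23 | C=C1CC[C@H]2C(C)(C)[C@H](O)CC[C@]2(C)[C@H]1C[C@]34O[C@H]3C(OC)(OC)C(COC(=O)[C@H](O[Si](CC)(CC)CC)[C@H](C)O[Si](CC)(CC)CC)=CC4=O | intermediate
29 | neomacrophorin I, (3R,5R,9S,10R,1'S,2'R,2''R,3''S) | C=C1CC[C@H]2C(C)(C)[C@H](O)CC[C@]2(C)[C@H]1C[C@]12O[C@H]1C(=O)C(COC(=O)[C@H](O)[C@H](C)O)=CC2=O | target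

Total step count: 22. Longest linear sequence: 19 steps (steps 1–5, 7–18, 21, 22).

Steps most likely to fail

Step 7. The conjugate addition should be dependable. The weak point is the benzylation, where the hindered, aggregated magnesium enolate may react too slowly. Proton exchange, attack on the ester of 6 or coupling of 6 with left-over 8 could then take over. The fallback replaces the SN2 alkylation by an aldol condensation and still makes C1–C10 and C9–C11.
- It sets out again from 9 and 8. The copper-catalysed addition is run in the presence of Me3SiCl and gives the trimethylsilyl enol ether F1.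
- Mukaiyama aldol addition of F1 to aldehyde 4 (BF3·OEt2, CH2Cl2, −78 °C) gives the β-hydroxy ketone F2.
- Mesylation and elimination (MsCl, Et3N, then DBU) give the benzylidene ketone F3, whose alkene geometry does not matter.
- Hydrogenation (H2, Pd/C, EtOAc), with delivery of hydrogen from the face away from the gem-dimethyl bridge, comes back to the route at 11.

Step 8. In this polyfunctional substrate the Lewis acid and anhydride may strip the aryl silyl ether or acetylate the ring. The C4 cation may also be captured by acetate or lose the C5 proton instead of a methyl proton. The fallback separates bond cleavage from alkene formation.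
- It sets out from 11. Dry HCl (4 M in dioxane, CH2Cl2, 0 °C → rt) opens the cyclobutane hydrochlorinatively and removes the primary silyl ether, giving the tertiary chloro keto alcohol F4.
- Dehydrochlorination with DBU (toluene, 80 °C) takes a proton from the accessible methyl groups rather than the shielded C5–H. It comes back to the route at 13 and bypasses 12.

Step 18. Facial selectivity may be poor, because the decalin stereocentres are remote from the flat dienone and may be mismatched with the tartrate complex. The second free hydroxyl group may also disturb that complex. The fallback moves the controlling element into the substrate as an auxiliary.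
- It sets out from 22. Transketalisation with (2S,4S)-pentane-2,4-diol (PPTS, benzene, 4 Å sieves) gives the C2-symmetric spiro-dioxane dienone F5.
- Nucleophilic epoxidation (t-BuOOH, DBU, CH2Cl2) under the control of the ketal methyl groups gives the epoxide F6.
- Esterification with 27 as in step 21 gives the ester F7.
- Aqueous HF in MeCN as in step 22 comes back to the route at 29.

Further compounds
F1 | step 7 | trimethylsilyl C8=C9 enol ether of the 10-alkylated pinanone | C[Si](C)(C)OC1=C[C@@](C)(CCCO[Si](C)(C)C(C)(C)C)[C@H]2C[C@@H]1C2(C)C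
F2 | step 7 | 9-[Ar(hydroxy)methyl]-10-alkyl pinanone (aldol adduct, carbinol and C9 epimers) | O=C1C(C(O)c3cc(OC)c(C(=O)OC)cc3O[Si](C(C)C)(C(C)C)C(C)C)[C@@](C)(CCCO[Si](C)(C)C(C)(C)C)[C@H]2C[C@@H]1C2(C)C
F3 | step 7 | 9-(Ar-methylidene)-10-alkyl pinanone | O=C1C(=Cc3cc(OC)c(C(=O)OC)cc3O[Si](C(C)C)(C(C)C)C(C)C)[C@@](C)(CCCO[Si](C)(C)C(C)(C)C)[C@H]2C[C@@H]1C2(C)C
F4 | step 8 | ring B 8-ketone with 5-(2-chloropropan-2-yl) and 10-(3-hydroxypropyl) groups | O=C1CC[C@@H](C(C)(C)Cl)[C@](C)(CCCO)C1Cc2cc(OC)c(C(=O)OC)cc2O[Si](C(C)C)(C(C)C)C(C)C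
F5 | step 18 | (2S,4S)-pentane-2,4-diyl ketal analogue of 22 | C=C1CC[C@H]2C(C)(C)[C@H](O)CC[C@]2(C)[C@H]1CC3=CC4(O[C@@H](C)C[C@H](C)O4)C(CO)=CC3=O
F6 | step 18 | (1'S,2'R)-epoxide of F5 | C=C1CC[C@H]2C(C)(C)[C@H](O)CC[C@]2(C)[C@H]1C[C@]34O[C@H]3C5(O[C@@H](C)C[C@H](C)O5)C(CO)=CC4=O
F7 | step 18 | C7' (2R,3S)-2,3-bis(triethylsilyloxy)butanoate of F6 | C=C1CC[C@H]2C(C)(C)[C@H](O)CC[C@]2(C)[C@H]1C[C@]34O[C@H]3C5(O[C@@H](C)C[C@H](C)O5)C(COC(=O)[C@H](O[Si](CC)(CC)CC)[C@H](C)O[Si](CC)(CC)CC)=CC4=O
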